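The route rests on disconnecting the C4–C5 bond of ring A (labdane numbering). Tying C20 and the oxygen on C6 together as a butenolide makes C5 its electrophilic β-carbon and places the C6 stereocentre, taken from (R)-5-(hydroxymethyl)butyrolactone, beside it. In one operation a sulfonyl-nitrile carbanion at C4 adds to C5, closing ring A, and the lactone enolate formed at C10 acylates itself with a Weinreb amide hung on C6, closing ring B. This sets C5 and C10 and leaves the lactone bridging the 1,3-diaxial positions C10 and C6 of ring B. The precursor is a 3,5-disubstituted butenolide carrying both chains.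

Key step: step 6

Remark: positions are numbered as in labdanes (decalin C1–C10; C18 and C19 on C4; C20 on C10; C17 on C8; side chain C11–C16); α is the face of H-5, β the face of C20. Compounds 1 and 3 are assumed to be commercial.

**Step 1**
Reactants: 1 (5R)-5-(hydroxymethyl)oxolan-2-one
Product: 2 (2R)-5-oxooxolane-2-carbaldehyde
Conditions: Dess–Martin periodinane, CH2Cl2, 0 °C to rt
Reagents that add atoms: none
Why: Dess–Martin oxidation of the primary alcohol; the stereocentre is not touched and the aldehyde is used at once to avoid α-epimerisation.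

**Step 2**
Reactants: 3 methyl 2-[bis(2,2,2-trifluoroethoxy)phosphoryl]acetate; 4 1-chloro-3-iodopropane
Product: 5 methyl 2-[bis(2,2,2-trifluoroethoxy)phosphoryl]-5-chloropentanoate (racemic)
Conditions: NaH, DMF, 0 °C to rt
Reagents that add atoms: none
Why: C-alkylation of the phosphonoacetate carbanion by SN2 displacement of iodide, the better leaving group of 4.

**Step 3**
Reactants: 2 (2R)-5-oxooxolane-2-carbaldehyde; 5 chloro phosphonate
Product: 6 methyl (2Z)-5-chloro-2-{[(2R)-5-oxooxolan-2-yl]methylidene}pentanoate
Conditions: KN(SiMe3)2, 18-crown-6, THF, −78 °C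
Reagents that add atoms: none
Why: Still–Gennari variant of the Horner–Wadsworth–Emmons olefination: the electron-poor phosphonate with a dissociated potassium counter-ion eliminates kinetically to the Z-enoate (ester cis to the lactone carbon), and −78 °C keeps the α-stereocentre of 2 intact.

**Step 4**
Reactants: 6 Z-enoate lactone
Product: 8 3-[(2R)-4-(3-chloropropyl)-5-oxo-2,5-dihydrofuran-2-yl]-N-methoxy-N-methylpropanamide, via hydroxy amide 7 (not isolated)
Conditions: AlMe3, MeNH(OMe)·HCl, CH2Cl2, 0 °C to rt; aq. HCl
Reagents that add atoms: N,O-dimethylhydroxylamine hydrochloride, CNOC.Cl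
Why: AlMe3-mediated Weinreb aminolysis opens the γ-lactone faster than it touches the hindered conjugated ester, and the C6 alkoxide so released closes onto the cis ester (translactonisation) to the butenolide, which moves O-6 from C9 to C20 without touching the C6 stereocentre.

**Step 5**
Reactants: 8 butenolide chloride; 9 2-(benzenesulfonyl)acetonitrile
Product: 10 3-{(2R)-4-[4-(benzenesulfonyl)-4-cyanobutyl]-5-oxo-2,5-dihydrofuran-2-yl}-N-methoxy-N-methylpropanamide (both epimers at the sulfonyl carbon)
Conditions: NaH (1 equiv), 9 in excess, NaI, DMF, 0 °C to rt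
Reagents that add atoms: none
Why: SN2 alkylation of the sodium salt of 9 by the primary halide (iodide exchange in situ); with one equivalent of base and the acidic pronucleophile in excess the butenolide γ-hydrogen is not removed, and the new centre at the sulfonyl carbon is an inconsequential mixture that is deprotonated in step 6.

**Step 6**
Reactants: 10 butenolide sulfonyl nitrile
Product: 13 tricyclic keto lactone (4β-cyano-9-oxo-4α-benzenesulfonyl trans-decalin whose C20 carbonyl on C10 is lactonised to O-6β), via lithium lactone enolate 11 (not isolated), via tetrahedral adduct 12 (not isolated)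
Conditions: LiN(SiMe3)2 (1.05 equiv), THF–DMPU, −78 °C to rt; aq. HCl
Reagents that add atoms: none
Why: LiN(SiMe3)2 deprotonates only C4, the carbon between the sulfonyl and cyano groups, and this carbanion adds to C5, the β-carbon of the butenolide (6-endo-trig), closing ring A through the C4–C5 bond; the lactone enolate released at C10 then attacks the Weinreb amide carbonyl C9 (6-exo-trig) and closes ring B, the lithium-chelated tetrahedral adduct giving the C9 ketone on acidic work-up. The closest known reaction type is the anionic Michael–Dieckmann (Michael–Claisen) annulation. C5 is set by addition to the planar butenolide on the face anti to the C6 side chain, the usual trans addition to 5-substituted butenolides. C10 is set by the tether: the amide chain hangs from C6 and can reach the enolate only from its own face, which gives the trans ring fusion (H-5α, C20 β) with the lactone spanning C10 and C6; at C4 the bulky sulfonyl group should take the equatorial and the small cyano group the axial (β) position. The step needs 1,4- rather than 1,2-addition and ring closure faster than proton transfer; the soft, fully stabilised donor, one equivalent of base and the irreversible acylation, which drains the unfavourable Michael equilibrium, should secure this.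

**Step 7**
Reactants: 13 tricyclic keto lactone
Product: 16 9,20-dihydroxy-4α-(benzenesulfonyl)-19,6β-olide (C9 carbinol epimers), via triol nitrile 14 (not isolated), via iminolactone 15 (not isolated)
Conditions: LiBH4, THF, 0 °C to rt; then 2 M HCl, THF, rt
Reagents that add atoms: water, O
Why: Hydride reduction by LiBH4 converts the C9 ketone and the strained bridged lactone into alkoxides while nitrile and sulfone are inert; the 6β-alkoxide adds to the syn-axial nitrile (5-exo-dig, Pinner-type) faster than the C20 alkoxide could close a six-membered imidate, and acid hydrolysis gives the γ-lactone, so that O-6 is transferred from C20 to C19; the C9 carbinol centre is not controlled and is erased in step 10.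

**Step 8**
Reactants: 16 diol lactone
Product: 17 20-O-tert-butyldimethylsilyl ether of 16
Conditions: TBSCl, imidazole, DMF, 0 °C
Reagents that add atoms: tert-butyldimethylsilyl chloride, CC(C)(C)[Si](C)(C)Cl
Why: Silylation is selective for the primary C20 hydroxyl over the hindered secondary C9 hydroxyl.

**Step 9**
Reactants: 17 silyl ether sulfone
Product: 18 20-(TBS-oxy)-9-hydroxy-19,6β-olide with H-4α
Conditions: SmI2, THF–DMPU, MeOH, −78 °C
Reagents that add atoms: none
Why: Reductive desulfonylation of an α-sulfonyl lactone by single-electron transfer from SmI2 gives the samarium enolate, which methanol protonates; because the lactone can only be cis-fused to ring A, H-4 ends α.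

**Step 10**
Reactants: 18 hydroxy lactone
Product: 19 20-(TBS-oxy)-9-oxo-19,6β-olide (H-4α, C8 unsubstituted)
Conditions: Dess–Martin periodinane, CH2Cl2, rt
Reagents that add atoms: none
Why: Dess–Martin oxidation of the secondary alcohol returns the C9 ketone; no stereocentre is formed.

**Step 11**
Reactants: 19 keto lactone
Product: 21 4α-methyl-8α-methyl-9-oxo-20-(TBS-oxy)-19,6β-olide, via C8-epimer mixture 20 (not isolated)
Conditions: LiN(i-Pr)2 (2.1 equiv), THF–DMPU, −78 °C; MeI; then DBU (cat.), toluene, rt
Reagents that add atoms: iodomethane, CI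
Why: Double enolate alkylation: the ketone enolises only toward C8 (C10 is quaternary) and the lactone at C4; MeI attacks the lactone enolate on the α face because C19 is held β by the lactone ring and the β face is screened by the axial C20 substituent, giving the 4α-methyl quaternary centre, and DBU then epimerises C8 via the enol to the equatorial 8α-methyl ketone.

**Step 12**
Reactants: 21 dimethyl keto lactone
Product: 22 9α,11-epoxide (spiro-oxirane at C9, oxygen α, CH2 β)
Conditions: Me3S(O)I, NaH, DMSO, rt to 50 °C
Reagents that add atoms: trimethylsulfoxonium iodide, C[S+](C)(C)=O.[I-]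
Why: Corey–Chaykovsky epoxidation: the sulfoxonium ylide adds reversibly and the betaine with the new C–C bond equatorial (C11 β) closes, giving the axial α-oxygen at C9, the sense usual for this ylide with hindered cyclohexanones.

**Step 13**
Reactants: 23 3-chloro-2-(chloromethyl)prop-1-ene; 24 prop-2-en-1-ol
Product: 25 2-(chloromethyl)-3-(prop-2-enyloxy)prop-1-ene
Conditions: NaH, THF, 0 °C to rt (23 in excess)
Reagents that add atoms: none
Why: Williamson ether synthesis; the allylic dichloride in excess limits substitution to one chloride.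

**Step 14**
Reactants: 22 epoxide; 25 allylic chloride
Product: 27 9α-hydroxy compound carrying CH2CH2C(=CH2)CH2OCH2CH=CH2 on C9β, via allylmagnesium chloride 26 (not isolated)
Conditions: Mg, THF, 0 °C; then 22, CuI (10 mol %), THF, −40 to 0 °C; aq. NH4Cl
Reagents that add atoms: none
Why: Copper-catalysed SN2 opening of the 1,1-disubstituted epoxide at its CH2 carbon by a 2-substituted allyl Grignard reagent whose two termini are equivalent, so no regiochemical question arises; the C9 configuration of the epoxide is retained and the neopentyl lactone carbonyl is shielded at low temperature.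

**Step 15**
Reactants: 27 diene alcohol
Product: 28 20-(TBS-oxy)-9α-hydroxy-15,16-epoxylabd-13-en-19,6β-olide (2,5-dihydrofuran side chain)
Conditions: second-generation Grubbs catalyst RuCl2(=CHPh)(PCy3)(H2IMes) (5 mol %), CH2Cl2, 40 °C
Reagents that add atoms: none
Why: Ring-closing metathesis of the 1,1-disubstituted and the monosubstituted alkene gives the 3-substituted 2,5-dihydrofuran with loss of ethene; no stereocentre is involved.

**Step 16**
Reactants: 28 silyl ether
Product: 29 9α,20-dihydroxy-15,16-epoxylabd-13-en-19,6β-olide
Conditions: Bu4NF, THF, 0 °C to rt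
Reagents that add atoms: none
Why: Fluoride-mediated cleavage of the silyl ether; lactone and tertiary alcohol are unaffected.

**Step 17**
Reactants: 29 diol
Product: 30 20-acetoxy-9α-hydroxy-15,16-epoxylabd-13-en-19,6β-olide
Conditions: Ac2O, pyridine, DMAP (cat.), CH2Cl2, 0 °C
Reagents that add atoms: acetic anhydride, CC(=O)OC(C)=O
Why: Acetylation of the primary alcohol under nucleophilic catalysis; the hindered tertiary 9-hydroxyl does not react.

**Step 18**
Reactants: 30 acetate
Product: 31 20-acetoxy-14-iodo-9α,13:15,16-diepoxylabdan-19,6β-olide (C13 as in the target, iodine trans to O-9 across C13–C14)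
Conditions: N-iodosuccinimide, NaHCO3, CH2Cl2, 0 °C, dark
Reagents that add atoms: N-iodosuccinimide, O=C1CCC(=O)N1I
Why: Iodoetherification: the 9α-hydroxyl attacks the more substituted carbon C13 of the iodonium ion (5-exo, Markovnikov) anti to iodine, which sets the spiro centre; the CH2O arm C16 should turn toward the more open C8 edge and the iodine-bearing C14 toward the C1 edge of the decalin, which corresponds to the configuration of the target at C13.

**Step 19**
Reactants: 31 iodo ether
Product: 32 20-acetoxy-9α,13R:15,16-diepoxylabd-14-en-19,6β-olide (target)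
Conditions: DBU, toluene, 80 °C
Reagents that add atoms: none
Why: E2 dehydroiodination: C13 is quaternary, so only H-15 can be lost anti to iodine, which gives the enol ether C14=C15 under non-acidic conditions that the acid-labile product tolerates.

**Compound list**
1 | (5R)-5-(hydroxymethyl)oxolan-2-one | OC[C@H]1CCC(=O)O1 | starting material
2 | (2R)-5-oxooxolane-2-carbaldehyde | O=C[C@H]1CCC(=O)O1 | intermediate
3 | methyl 2-[bis(2,2,2-trifluoroethoxy)phosphoryl]acetate | COC(=O)CP(=O)(OCC(F)(F)F)OCC(F)(F)F | starting material
4 | 1-chloro-3-iodopropane | ClCCCI | starting material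
5 | methyl 2-[bis(2,2,2-trifluoroethoxy)phosphoryl]-5-chloropentanoate (racemic) | COC(=O)C(CCCCl)P(=O)(OCC(F)(F)F)OCC(F)(F)F | intermediate
6 | methyl (2Z)-5-chloro-2-{[(2R)-5-oxooxolan-2-yl]methylidene}pentanoate | COC(=O)/C(CCCCl)=C\[C@H]1CCC(=O)O1 | intermediate
7 | methyl (2Z,4R)-2-(3-chloropropyl)-4-hydroxy-7-[methoxy(methyl)amino]-7-oxohept-2-enoate (formed as its aluminium alkoxide) | COC(=O)/C(CCCCl)=C\[C@H](O)CCC(=O)N(C)OC | intermediate
8 | 3-[(2R)-4-(3-chloropropyl)-5-oxo-2,5-dihydrofuran-2-yl]-N-methoxy-N-methylpropanamide | CON(C)C(=O)CC[C@@H]1C=C(CCCCl)C(=O)O1 | intermediate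
9 | 2-(benzenesulfonyl)acetonitrile | N#CCS(=O)(=O)c1ccccc1 | starting material
10 | 3-{(2R)-4-[4-(benzenesulfonyl)-4-cyanobutyl]-5-oxo-2,5-dihydrofuran-2-yl}-N-methoxy-N-methylpropanamide (both epimers at the sulfonyl carbon) | CON(C)C(=O)CC[C@@H]1C=C(CCCC(C#N)S(=O)(=O)c2ccccc2)C(=O)O1 | intermediate
11 | lithium lactone enolate of the Michael adduct (ring A closed, enolate at C10) | [Li+].[O-]C1=C2CCC[C@@](C#N)(S(=O)(=O)c3ccccc3)[C@@H]2[C@@H](CCC(=O)N(C)OC)O1 | intermediate
12 | lithium salt of the tetrahedral adduct at C9 (ring B closed) | O=C1O[C@@H]2CCC([O-])(N(C)OC)[C@]13CCC[C@@](C#N)(S(=O)(=O)c4ccccc4)[C@H]23.[Li+] | intermediate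
13 | tricyclic keto lactone: 4β-cyano-9-oxo-4α-(benzenesulfonyl) trans-decalin, C20 carbonyl on C10 lactonised to O-6β, H-5α | O=C1O[C@@H]2CCC(=O)[C@]13CCC[C@@](C#N)(S(=O)(=O)c4ccccc4)[C@H]23 | intermediate
14 | 4β-cyano-4α-(benzenesulfonyl) trans-decalin-6β,9,20-triol (formed as alkoxides) | OC[C@]12CCC[C@@](C#N)(S(=O)(=O)c3ccccc3)[C@@H]1[C@H](O)CCC2O | intermediate
15 | cyclic imidate from O-6β and the C19 nitrile of 14 | OC[C@@]12CCC[C@]3(S(=O)(=O)c4ccccc4)C(=N)O[C@H](CCC1O)[C@H]23 | intermediate
16 | 9,20-dihydroxy-4α-(benzenesulfonyl)-19,6β-olide (C9 carbinol epimers) | OC[C@@]12CCC[C@]3(S(=O)(=O)c4ccccc4)C(=O)O[C@H](CCC1O)[C@H]23 | intermediate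
17 | 20-O-tert-butyldimethylsilyl ether of 16 | CC(C)(C)[Si](C)(C)OC[C@@]12CCC[C@]3(S(=O)(=O)c4ccccc4)C(=O)O[C@H](CCC1O)[C@H]23 | intermediate
18 | 20-(TBS-oxy)-9-hydroxy-19,6β-olide with H-4α | CC(C)(C)[Si](C)(C)OC[C@@]12CCC[C@@H]3C(=O)O[C@H](CCC1O)[C@H]23 | intermediate
19 | 20-(TBS-oxy)-9-oxo-19,6β-olide with H-4α | CC(C)(C)[Si](C)(C)OC[C@@]12CCC[C@@H]3C(=O)O[C@H](CCC1=O)[C@H]23 | intermediate
20 | 4α-methyl-8-methyl-9-oxo-20-(TBS-oxy)-19,6β-olide, mixture of C8 epimers | CC(C)(C)[Si](C)(C)OC[C@@]12CCC[C@]3(C)C(=O)O[C@H](CC(C)C1=O)[C@H]23 | intermediate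
21 | 4α,8α-dimethyl-9-oxo-20-(TBS-oxy)-19,6β-olide | CC(C)(C)[Si](C)(C)OC[C@@]12CCC[C@]3(C)C(=O)O[C@H](C[C@@H](C)C1=O)[C@H]23 | intermediate
22 | 9α,11-epoxide of 21 (spiro-oxirane, oxygen α, CH2 β) | CC(C)(C)[Si](C)(C)OC[C@@]12CCC[C@]3(C)C(=O)O[C@H](C[C@@H](C)[C@]14CO4)[C@H]23 | intermediate
23 | 3-chloro-2-(chloromethyl)prop-1-ene | C=C(CCl)CCl | starting material
24 | prop-2-en-1-ol | C=CCO | starting material
25 | 2-(chloromethyl)-3-(prop-2-enyloxy)prop-1-ene | C=CCOCC(=C)CCl | intermediate
26 | {2-[(prop-2-enyloxy)methyl]prop-2-enyl}magnesium chloride | C=CCOCC(=C)C[Mg]Cl | intermediate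
27 | 9α-hydroxy compound with CH2CH2C(=CH2)CH2OCH2CH=CH2 on C9β (20-TBS ether, 19,6β-olide) | CC(C)(C)[Si](C)(C)OC[C@@]12CCC[C@]3(C)C(=O)O[C@H](C[C@@H](C)[C@]1(O)CCC(=C)COCC=C)[C@H]23 | intermediate
28 | 20-(TBS-oxy)-9α-hydroxy-15,16-epoxylabd-13-en-19,6β-olide | CC(C)(C)[Si](C)(C)OC[C@@]12CCC[C@]3(C)C(=O)O[C@H](C[C@@H](C)[C@]1(O)CCC4=CCOC4)[C@H]23 | intermediate
29 | 9α,20-dihydroxy-15,16-epoxylabd-13-en-19,6β-olide | OC[C@@]12CCC[C@]3(C)C(=O)O[C@H](C[C@@H](C)[C@]1(O)CCC4=CCOC4)[C@H]23 | intermediate
30 | 20-acetoxy-9α-hydroxy-15,16-epoxylabd-13-en-19,6β-olide | CC(=O)OC[C@@]12CCC[C@]3(C)C(=O)O[C@H](C[C@@H](C)[C@]1(O)CCC4=CCOC4)[C@H]23 | intermediate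
31 | 20-acetoxy-14-iodo-9α,13:15,16-diepoxylabdan-19,6β-olide (C13 as in the target, iodine trans to O-9) | CC(=O)OC[C@@]12CCC[C@]3(C)C(=O)O[C@H](C[C@@H](C)[C@]14CC[C@]1([C@@H](I)COC1)O4)[C@H]23 | intermediate
32 | 20-acetoxy-9α,13R:15,16-diepoxylabd-14-en-19,6β-olide | CC(=O)OC[C@@]12CCC[C@]3(C)C(=O)O[C@H](C[C@@H](C)[C@]14CC[C@]1(C=COC1)O4)[C@H]23 | target

**Step count**
Total: 19 steps. Longest linear sequence: 17 steps (from 1 through steps 1, 3–12 and 14–19).

**Steps most likely to fail**

1. Step 6. The Michael addition of the doubly stabilised carbanion lies on the unfavourable side. If acylation at C10 does not drain it, proton transfer to the transient enolate, 1,2-addition, or epimerisation at C6 through γ-deprotonation of the butenolide could take over. Fallback: set out from 10 and close ring A first under proton-transfer conditions (catalytic DBU, MeCN, rt), where the neutral Michael addition is downhill, to give the bicyclic Michael adduct lactone F1. F1 is then enolised at C10, its most acidic position, with LiN(SiMe3)2 in THF (−78 to 0 °C) and closes ring B onto the Weinreb amide, which comes back to the route at 13.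

2. Step 12. Methylene transfer to the very hindered C9 ketone may be slow, so that enolisation or attack from the wrong face (epimeric epoxide) competes. Fallback: set out from 21, methylenate the ketone by a Wittig reaction (Ph3P=CH2, toluene, 80 °C) to the exocyclic alkene F2, and epoxidise with m-chloroperbenzoic acid (NaHCO3, CH2Cl2). The peracid should approach from the α face because the β face is screened by the axial C20 substituent, which comes back to the route at 22.

3. Step 18. The capture of the iodonium ion may show poor facial selectivity at C13, giving the spiro epimer as well. Fallback: set out from 30 and close the spiro ether by an aerobic Wacker-type cyclisation (Pd(O2CCF3)2, a chiral pyridine–oxazoline ligand, Na2CO3, O2, toluene, 80 °C). Oxypalladation by the 9α-hydroxyl and β-hydride elimination toward C15 give the enol ether directly, with the ligand steering the face, which comes back to the route at 32; no new compound is made (F0).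

Further compounds
F1 | step 6 | bicyclic Michael adduct lactone (ring A closed, C10–H, Weinreb amide chain on C6; C10 not defined) | O=C1C2CCC[C@@](C#N)(S(=O)(=O)c3ccccc3)[C@@H]2[C@@H](CCC(=O)N(C)OC)O1
F2 | step 12 | 9(11)-exocyclic alkene of 21 (4α,8α-dimethyl-9-methylidene-20-(TBS-oxy)-19,6β-olide) | CC(C)(C)[Si](C)(C)OC[C@@]12CCC[C@]3(C)C(=O)O[C@H](C[C@@H](C)C1=C)[C@H]23
F0 | step 18 | none | none
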